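**Retrosynthetic overview**
- The target is 5R,6S,5'S, with O5 and O6 trans on the five-membered ring. The last operations are a Suzuki–Miyaura coupling of the C3–Cl core with a (1E,3E,5S)-dienylboronate, then O5 desilylation. The boronate comes from (S)-2-methylbutan-1-ol by oxidation, Wittig and boron–Wittig reactions.
- Ring order: the pyridine is bought and a temporary dioxolanone ring is made first. The cyclopentanone ring is closed last (C7–C7a) by Br/Mg exchange and attack on the dioxolanone carbonyl, which unmasks O6 alone for acetylation.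
- C4a–C5: 4-lithiated 5-bromo-2-chloropyridine adds to a chiral α-keto ester (sets C5).
- C5–C6: oxalylation of the enolate of the pivalaldehyde acetal of (R)-lactic acid (sets C6 by self-regeneration of the stereocentre).

Assumption: core atoms are numbered as in cyclopenta[c]pyridine (C1, N2, C3, C4, C4a, C5, C6, C7, C7a); LiN(iPr)2, lithium 2,2,6,6-tetramethylpiperidide and iPrMgCl·LiCl are used as purchased reagents.

Step 1
Reactants: 1 (R)-lactic acid; 2 pivalaldehyde (2,2-dimethylpropanal)
Product: 3 (2R,5R)-2-tert-butyl-5-methyl-1,3-dioxolan-4-one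
Conditions: p-TsOH·H2O (cat.), pentane, reflux, Dean–Stark; recrystallisation from pentane, −78 °C
Reagents that add atoms: none
Why: Acid-catalysed acetalisation leaves the lactic acid centre untouched and forms the new acetal centre mainly cis (tert-butyl and methyl on the same face), and crystallisation gives the pure cis isomer.

Step 2
Reactants: 3 (2R,5R)-2-tert-butyl-5-methyl-1,3-dioxolan-4-one; 4 methyl chlorooxoacetate
Product: 6 methyl 2-[(2R,4S)-2-tert-butyl-4-methyl-5-oxo-1,3-dioxolan-4-yl]-2-oxoacetate, via lithium enolate 5 (not isolated)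
Conditions: LiN(iPr)2 (1.05 equiv), THF, −78 °C, 30 min; inverse addition to 4 (1.5 equiv), THF, −78 °C
Reagents that add atoms: none
Why: Claisen-type C-acylation of the Seebach enolate (self-regeneration of stereocentres) occurs on the face anti to tert-butyl, so the oxalyl carbon takes the place of the former hydrogen and sets the quaternary carbinol carbon (future C6, S).

Step 3
Reactants: 7 5-bromo-2-chloropyridine; 6 methyl 2-[(2R,4S)-2-tert-butyl-4-methyl-5-oxo-1,3-dioxolan-4-yl]-2-oxoacetate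
Product: 10 methyl (2R)-2-(5-bromo-2-chloropyridin-4-yl)-2-[(2R,4S)-2-tert-butyl-4-methyl-5-oxo-1,3-dioxolan-4-yl]-2-(triethylsilyloxy)acetate, via aryllithium 8 (not isolated), via lithium alkoxide 9 (not isolated)
Conditions: 7, LiN(iPr)2 (1.05 equiv), THF, −78 °C, 30 min; 6, −78 °C, 1 h; Et3SiOTf (2.5 equiv), −78 to −30 °C
Reagents that add atoms: triethylsilyl trifluoromethanesulfonate, CC[Si](CC)(CC)OS(=O)(=O)C(F)(F)F
Why: Directed ortho-lithiation next to bromine is followed by 1,2-addition to the keto carbonyl (the most electrophilic of the three), where Felkin–Anh/Cornforth control sets the new carbinol centre (future C5, R) because, in the rotamer with C=O antiperiplanar to the ring C–O bond, the aryl group enters anti to the exocyclic methyl, over the tied-back lactone carbon on the ring face remote from tert-butyl, and cold silylation then blocks retro-aldol scrambling.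

Step 4
Reactants: 10 methyl (2R)-2-(5-bromo-2-chloropyridin-4-yl)-2-[(2R,4S)-2-tert-butyl-4-methyl-5-oxo-1,3-dioxolan-4-yl]-2-(triethylsilyloxy)acetate
Product: 13 methyl (5R,6S)-6-acetoxy-3-chloro-6-methyl-7-oxo-5-(triethylsilyloxy)-6,7-dihydro-5H-cyclopenta[c]pyridine-5-carboxylate, via arylmagnesium chloride 11 (not isolated), via magnesium alkoxide 12 (not isolated)
Conditions: iPrMgCl·LiCl (1.1 equiv), THF, −40 to −10 °C; then Ac2O (4 equiv), DMAP (0.2 equiv), −10 °C to rt
Reagents that add atoms: acetic anhydride, CC(=O)OC(C)=O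
Why: In this Parham-type cyclisation, Br/Mg exchange on the electron-poor pyridine outruns attack on the hindered esters, the arylmagnesium (too weakly carbanionic for O-to-C silyl migration) closes the five-membered ring by acyl substitution at the lactone carbonyl with loss of pivalaldehyde, and the unmasked C6 alkoxide is the only free oxygen when Ac2O arrives, so no stereocentre is touched and only O6 is acetylated.

Step 5
Reactants: 14 (S)-2-methylbutan-1-ol
Product: 15 (S)-2-methylbutanal
Conditions: TEMPO (1 mol %), KBr (10 mol %), NaOCl (1.1 equiv), NaHCO3, CH2Cl2/H2O, 0 °C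
Reagents that add atoms: none
Why: Anelli oxidation stops at the aldehyde under buffered biphasic conditions at 0 °C, so the α-stereocentre bought with 14 is not epimerised.

Step 6
Reactants: 15 (S)-2-methylbutanal; 16 2-(triphenylphosphoranylidene)propanal
Product: 17 (2E,4S)-2,4-dimethylhex-2-enal
Conditions: toluene, 100 °C, 24 h
Reagents that add atoms: none
Why: Wittig olefination with the stabilised formyl ylide gives the E-trisubstituted enal, and the neutral medium leaves the allylic S centre intact.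

Step 7
Reactants: 18 bis(4,4,5,5-tetramethyl-1,3,2-dioxaborolan-2-yl)methane; 17 (2E,4S)-2,4-dimethylhex-2-enal
Product: 20 2-[(1E,3E,5S)-3,5-dimethylhepta-1,3-dien-1-yl]-4,4,5,5-tetramethyl-1,3,2-dioxaborolane, via lithiated diborylmethane 19 (not isolated)
Conditions: 18 (1.2 equiv), lithium 2,2,6,6-tetramethylpiperidide (1.2 equiv), THF, 0 °C, 10 min; 17, −78 °C to rt
Reagents that add atoms: none
Why: In this boron–Wittig olefination, 1,2-addition of the α-diboryl carbanion to the enal and syn B–O elimination give the new E-alkenylboronate, while the existing E-alkene and the S centre are untouched.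

Step 8
Reactants: 13 methyl (5R,6S)-6-acetoxy-3-chloro-6-methyl-7-oxo-5-(triethylsilyloxy)-6,7-dihydro-5H-cyclopenta[c]pyridine-5-carboxylate; 20 2-[(1E,3E,5S)-3,5-dimethylhepta-1,3-dien-1-yl]-4,4,5,5-tetramethyl-1,3,2-dioxaborolane
Product: 21 methyl (5R,6S)-6-acetoxy-3-[(1E,3E,5S)-3,5-dimethylhepta-1,3-dien-1-yl]-6-methyl-7-oxo-5-(triethylsilyloxy)-6,7-dihydro-5H-cyclopenta[c]pyridine-5-carboxylate
Conditions: Pd(OAc)2 (5 mol %), SPhos (10 mol %), K3PO4 (2 equiv), THF/H2O 10:1, 45 °C
Reagents that add atoms: none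
Why: In this Suzuki–Miyaura coupling the C3–Cl bond (α to nitrogen, para to the ketone) adds readily to zerovalent palladium, the dienyl group is transferred with retention of E,E geometry, and the non-enolisable, O5-silylated core tolerates K3PO4.

Step 9
Reactants: 21 methyl (5R,6S)-6-acetoxy-3-[(1E,3E,5S)-3,5-dimethylhepta-1,3-dien-1-yl]-6-methyl-7-oxo-5-(triethylsilyloxy)-6,7-dihydro-5H-cyclopenta[c]pyridine-5-carboxylate
Product: 22 methyl (5R,6S)-6-acetoxy-3-[(1E,3E,5S)-3,5-dimethylhepta-1,3-dien-1-yl]-5-hydroxy-6-methyl-7-oxo-6,7-dihydro-5H-cyclopenta[c]pyridine-5-carboxylate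
Conditions: HF·pyridine, THF/pyridine, 0 °C to rt
Reagents that add atoms: none
Why: Fluoride-mediated desilylation in a mildly acidic medium frees the tertiary C5 hydroxyl without base, so retro-aldol opening and acetate cleavage are avoided and acetyl migration to the trans-disposed O5 is geometrically impossible.

**Compound list**
1 | (R)-lactic acid | C[C@@H](O)C(=O)O | starting material
2 | pivalaldehyde | CC(C)(C)C=O | starting material
3 | (2R,5R)-2-tert-butyl-5-methyl-1,3-dioxolan-4-one | C[C@H]1O[C@@H](C(C)(C)C)OC1=O | intermediate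
4 | methyl chlorooxoacetate | COC(=O)C(=O)Cl | starting material
5 | lithium (2R)-2-tert-butyl-5-methyl-1,3-dioxol-4-olate (enolate of 3) | CC1=C(O[Li])O[C@H](C(C)(C)C)O1 | intermediate
6 | methyl 2-[(2R,4S)-2-tert-butyl-4-methyl-5-oxo-1,3-dioxolan-4-yl]-2-oxoacetate | C[C@@]1(C(=O)C(=O)OC)O[C@@H](C(C)(C)C)OC1=O | intermediate
7 | 5-bromo-2-chloropyridine | Clc1ccc(Br)cn1 | starting material
8 | (5-bromo-2-chloropyridin-4-yl)lithium | Clc1cc([Li])c(Br)cn1 | intermediate
9 | lithium alkoxide of methyl (2R)-2-(5-bromo-2-chloropyridin-4-yl)-2-[(2R,4S)-2-tert-butyl-4-methyl-5-oxo-1,3-dioxolan-4-yl]-2-hydroxyacetate | COC(=O)[C@@](O[Li])(c1cc(Cl)ncc1Br)[C@]1(C)O[C@@H](C(C)(C)C)OC1=O | intermediate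
10 | methyl (2R)-2-(5-bromo-2-chloropyridin-4-yl)-2-[(2R,4S)-2-tert-butyl-4-methyl-5-oxo-1,3-dioxolan-4-yl]-2-(triethylsilyloxy)acetate | COC(=O)[C@@](O[Si](CC)(CC)CC)(c1cc(Cl)ncc1Br)[C@]1(C)O[C@@H](C(C)(C)C)OC1=O | intermediate
11 | arylmagnesium chloride from 10 (Br on the pyridine replaced by MgCl, all stereocentres as in 10) | COC(=O)[C@@](O[Si](CC)(CC)CC)(c1cc(Cl)ncc1[Mg]Cl)[C@]1(C)O[C@@H](C(C)(C)C)OC1=O | intermediate
12 | chloromagnesium alkoxide of methyl (5R,6S)-3-chloro-6-hydroxy-6-methyl-7-oxo-5-(triethylsilyloxy)-6,7-dihydro-5H-cyclopenta[c]pyridine-5-carboxylate | Clc1cc2c(cn1)C(=O)[C@@](C)(O[Mg]Cl)[C@@]2(O[Si](CC)(CC)CC)C(=O)OC | intermediate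
13 | methyl (5R,6S)-6-acetoxy-3-chloro-6-methyl-7-oxo-5-(triethylsilyloxy)-6,7-dihydro-5H-cyclopenta[c]pyridine-5-carboxylate | Clc1cc2c(cn1)C(=O)[C@@](C)(OC(C)=O)[C@@]2(O[Si](CC)(CC)CC)C(=O)OC | intermediate
14 | (S)-2-methylbutan-1-ol | CC[C@H](C)CO | starting material
15 | (S)-2-methylbutanal | CC[C@H](C)C=O | intermediate
16 | 2-(triphenylphosphoranylidene)propanal | CC(C=O)=P(c1ccccc1)(c1ccccc1)c1ccccc1 | starting material
17 | (2E,4S)-2,4-dimethylhex-2-enal | CC[C@H](C)/C=C(C)/C=O | intermediate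
18 | bis(4,4,5,5-tetramethyl-1,3,2-dioxaborolan-2-yl)methane | CC1(C)OB(CB2OC(C)(C)C(C)(C)O2)OC1(C)C | starting material
19 | [bis(4,4,5,5-tetramethyl-1,3,2-dioxaborolan-2-yl)methyl]lithium | [Li]C(B1OC(C)(C)C(C)(C)O1)B1OC(C)(C)C(C)(C)O1 | intermediate
20 | 2-[(1E,3E,5S)-3,5-dimethylhepta-1,3-dien-1-yl]-4,4,5,5-tetramethyl-1,3,2-dioxaborolane | CC[C@H](C)/C=C(C)/C=C/B1OC(C)(C)C(C)(C)O1 | intermediate
21 | methyl (5R,6S)-6-acetoxy-3-[(1E,3E,5S)-3,5-dimethylhepta-1,3-dien-1-yl]-6-methyl-7-oxo-5-(triethylsilyloxy)-6,7-dihydro-5H-cyclopenta[c]pyridine-5-carboxylate | CC[C@H](C)/C=C(C)/C=C/c1cc2c(cn1)C(=O)[C@@](C)(OC(C)=O)[C@@]2(O[Si](CC)(CC)CC)C(=O)OC | intermediate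
22 | methyl (5R,6S)-6-acetoxy-3-[(1E,3E,5S)-3,5-dimethylhepta-1,3-dien-1-yl]-5-hydroxy-6-methyl-7-oxo-6,7-dihydro-5H-cyclopenta[c]pyridine-5-carboxylate | CC[C@H](C)/C=C(C)/C=C/c1cc2c(cn1)C(=O)[C@@](C)(OC(C)=O)[C@@]2(O)C(=O)OC | target

Total step count: 9.
Longest linear sequence: 6 steps (1, 2, 3, 4, 8, 9).

**Steps most likely to fail**

**Step 3.** The C5 configuration rests on an open-chain induction model. Attack from the methyl side would give the C5 epimer, and the hindered ketone may lose out to the ester or lactone carbonyl.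
- The fallback sets out from 5 and comes back at 10. It reverses the order in which the two carbon groups reach C5.
- Enolate 5 adds, anti to tert-butyl, to commercial 5-bromo-2-chloropyridine-4-carbaldehyde. This gives (2R,5S)-5-[(5-bromo-2-chloropyridin-4-yl)(hydroxy)methyl]-2-tert-butyl-5-methyl-1,3-dioxolan-4-one F1.
- Dess–Martin periodinane oxidises it to (2R,5S)-5-(5-bromo-2-chloropyridine-4-carbonyl)-2-tert-butyl-5-methyl-1,3-dioxolan-4-one F2, now the only ketone present.
- 1-Methoxyvinyllithium, a methoxycarbonyl anion equivalent, adds at −78 °C. Et3SiOTf traps the alkoxide as (2R,5S)-5-[(1S)-1-(5-bromo-2-chloropyridin-4-yl)-2-methoxy-1-(triethylsilyloxy)prop-2-en-1-yl]-2-tert-butyl-5-methyl-1,3-dioxolan-4-one F3.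
- Ozonolysis of the enol ether (O3, CH2Cl2, −78 °C; Me2S) turns C(OMe)=CH2 into CO2Me, which is 10.
- The group that arrives last occupies the same place in space. The same facial bias that gave the wrong epimer in step 3 therefore gives the right one here.

**Step 4.** Alkoxide 12 is a β-alkoxy ester next to a ketone. Retro-aldol opening would pass through an achiral diketone enolate and racemise both ring centres. O-to-C silyl shift and intermolecular attack are further risks.
- The fallback sets out from 10 and comes back at 13. It installs the acetate before ring closure and changes the acyl acceptor.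
- Me(MeO)NH·HCl/AlMe3 (CH2Cl2, 0 °C to rt) opens the dioxolanone to methyl (2R,3S)-2-(5-bromo-2-chloropyridin-4-yl)-3-hydroxy-4-[methoxy(methyl)amino]-3-methyl-4-oxo-2-(triethylsilyloxy)butanoate F4.
- Ac2O/DMAP gives methyl (2R,3S)-3-acetoxy-2-(5-bromo-2-chloropyridin-4-yl)-4-[methoxy(methyl)amino]-3-methyl-4-oxo-2-(triethylsilyloxy)butanoate F5.
- iPrMgCl·LiCl (THF, −40 to 0 °C) then closes the five-membered ring onto the Weinreb amide. Its chelated adduct collapses only on work-up to 13, so a free C6 alkoxide never sits beside the ketone.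

**Step 2.** O-acylation of 5, or aldol attack of 5 on the very electrophilic product 6, may dominate.
- The fallback sets out from 5 and comes back at 6. It replaces the acylation by an aldol–oxidation pair.
- Enolate 5 adds to freshly cracked methyl glyoxylate (THF, −78 °C, anti to tert-butyl). This gives methyl 2-[(2R,4S)-2-tert-butyl-4-methyl-5-oxo-1,3-dioxolan-4-yl]-2-hydroxyacetate F6 as a mixture of carbinol epimers, which does not matter.
- Dess–Martin periodinane (CH2Cl2, rt) oxidises F6 to 6.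

**Further compounds**
F1 | step 3 | (2R,5S)-5-[(5-bromo-2-chloropyridin-4-yl)(hydroxy)methyl]-2-tert-butyl-5-methyl-1,3-dioxolan-4-one (carbinol epimers) | C[C@@]1(C(O)c2cc(Cl)ncc2Br)O[C@@H](C(C)(C)C)OC1=O
F2 | step 3 | (2R,5S)-5-(5-bromo-2-chloropyridine-4-carbonyl)-2-tert-butyl-5-methyl-1,3-dioxolan-4-one | C[C@@]1(C(=O)c2cc(Cl)ncc2Br)O[C@@H](C(C)(C)C)OC1=O
F3 | step 3 | (2R,5S)-5-[(1S)-1-(5-bromo-2-chloropyridin-4-yl)-2-methoxy-1-(triethylsilyloxy)prop-2-en-1-yl]-2-tert-butyl-5-methyl-1,3-dioxolan-4-one | COC(=C)[C@@](O[Si](CC)(CC)CC)(c1cc(Cl)ncc1Br)[C@]1(C)O[C@@H](C(C)(C)C)OC1=O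
F4 | step 4 | methyl (2R,3S)-2-(5-bromo-2-chloropyridin-4-yl)-3-hydroxy-4-[methoxy(methyl)amino]-3-methyl-4-oxo-2-(triethylsilyloxy)butanoate | COC(=O)[C@@](O[Si](CC)(CC)CC)(c1cc(Cl)ncc1Br)[C@](C)(O)C(=O)N(C)OC
F5 | step 4 | methyl (2R,3S)-3-acetoxy-2-(5-bromo-2-chloropyridin-4-yl)-4-[methoxy(methyl)amino]-3-methyl-4-oxo-2-(triethylsilyloxy)butanoate | COC(=O)[C@@](O[Si](CC)(CC)CC)(c1cc(Cl)ncc1Br)[C@](C)(OC(C)=O)C(=O)N(C)OC
F6 | step 2 | methyl 2-[(2R,4S)-2-tert-butyl-4-methyl-5-oxo-1,3-dioxolan-4-yl]-2-hydroxyacetate (carbinol epimers) | C[C@@]1(C(O)C(=O)OC)O[C@@H](C(C)(C)C)OC1=O
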